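## Analysis of the target

The target 52 is a 36-membered macrolactone. The ring runs from the lactone carbonyl C1 to the carbinol C35, whose oxygen closes it, and C35 carries an exocyclic (2S)-hexan-2-yl group (C36–C40, methyl on C36). C1–C3 form a (2Z)-3-methyl enoate; C4–C34 are a saturated chain with nine secondary hydroxyls on C7, C9, C13, C17, C21, C25, C27, C29 and C33. There are eleven stereocentres (7S, 9R, 13S, 17R, 21R, 25S, 27S, 29S, 33R, 35R, 36S in open-chain numbering). The 1,3 pairs are C7/C9 syn, C25/C27 syn, C27/C29 anti and C33/C35 syn, with C35/C36 anti. The 1,5 pairs are C9/C13 anti, C13/C17 syn, C17/C21 syn, C21/C25 anti and C29/C33 syn. Sensitive points are the Z-trisubstituted enoate (isomerisation or deconjugation once the carboxyl is activated), the lactone beside free hydroxyls (acyl migration) and the hindered C35 carbinol that must be acylated. The main difficulty is that the 1,5-related carbinols are insulated by three methylenes, so no centre can steer the next and each must be set by a reagent. The strategy rests on the carbinols C21 and C25, which flank the methylenes C22–C24 in a 1,5-anti relationship near the middle of the chain: exactly what a three-carbon allyl linchpin placed between two aldehydes delivers.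

## Retrosynthetic reasoning

**Ring opening.** The target 52 is traced back to the nonakis-silyl ether 51, and the ring of 51 is cut at the C1–O35 ester bond to give seco-acid 49. This is the only carbon–heteroatom bond of the ring; cutting it leaves an unbranched chain with a single free hydroxyl. The forward step must acylate the hindered O35 without disturbing the Z-enoate.

**Differentiating O35.** Acid 49 comes from methyl ester 48, and 48 from 47, in which O35 alone is a 4-methoxybenzyl ether among nine silyl ethers. This lets O35 be unveiled oxidatively while every other oxygen stays masked.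

**Revealing the retron.** Removing the silyl groups on O21 and O25 (47 to 46) and restoring an E double bond at C23=C24 gives the ene-diol 45. The unit C21(OH)–C22–C23=C24–C25(OH) with 1,5-anti carbinols is the signature of a double allylboration.

**Central disconnection.** In 45 the bonds C24–C25 and C21–C22 are cut, giving aldehyde 20 (C25–C40), aldehyde 38 (C1–C21) and allenylboronate 42, which supplies C22–C24. The cut lies near the middle of the chain, so the two aldehydes are of similar size, and it creates two stereocentres and two C–C bonds in one flask. The forward reaction must add the two aldehydes in a fixed order, set C25 by reagent control and relay that information to C21.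

**Aldehyde 20.** Four reagent-controlled allylations with boranes 7 or 17 cut C26–C27 (from 16), C28–C29 (from 13), C32–C33 (from 10) and C34–C35 (from 6). The terminal alkene left by each allylation is either cleaved to the next aldehyde (1,3 spacing) or hydroformylated (1,5 spacing: C29–C30 from 12). Aldehyde 6 carries C36 and goes back through 5 and 4 to imide 3, made from 1 and 2; the C36 methyl is introduced by auxiliary-controlled alkylation.

**Aldehyde 38.** The same two operations are used from the other end. Hydroformylation cuts C20–C21, C16–C17 and C12–C13; allylation with 7 or 17 cuts C17–C18, C13–C14, C9–C10 and C7–C8. This leads back to aldehyde 26, whose Z-enoate is cut at C3–C4 into vinyl iodide 22 (from ynoate 21) and alkene 23. The enoate is built first, so the C21 aldehyde appears directly in the last hydroformylation with no protecting-group or oxidation steps at that terminus.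

**Linchpin 42.** The boronate is cut at the C–B bond and made from propargyl bromide 39.

## Alternatives that were turned down

**Alternative 1:** The ring would be cut at C3–C4, with the ester to O35 already in place. The open-chain ester A1 carries a terminal C4=C5 alkene and a (Z)-3-iodobut-2-enoate on O35. Hydroboration of the alkene with 9-BBN and an intramolecular B-alkyl Suzuki–Miyaura coupling (Pd(dppf)Cl2, Ph3As, Cs2CO3) would join C4 to C3 and give macrolactone A2, the same structure as 51.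
- For it: the hindered O35 is acylated intermolecularly by a small acid that can be used in excess, and the Z geometry is carried by the vinyl iodide with retention, so no Z-enoic acid is ever activated. On both points it is stronger than the chosen route.
- Against it: the alkylborane must find the palladium-bound vinyl group across a 36-atom tether at high dilution, where the base-assisted transmetalation is slow. Protodeboronation, β-hydride elimination and intermolecular coupling compete, and the base-labile β-iodoenoate ester sits in aqueous carbonate throughout.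
- Comparison: the disconnection removes only three carbons. The whole C4–C40 chain with eleven stereocentres must still be built, and this plan says nothing about how. The chosen strategy spends its key step where the complexity lies, uses the C3–C4 Suzuki bond in its easy intermolecular form (step 18) and closes the ring by lactonisation of a chain whose only free hydroxyl is O35.

**Alternative 2:** The bonds C8–C9 and C13–C14 would be cut, C9–C13 coming from pentane-1,5-diol A3. Both carbinol carbons of A3 would be allylated at the alcohol oxidation level by an allyl ester under [Ir(cod)Cl]2, a chiral BINAP-type bisphosphine, 4-chloro-3-nitrobenzoic acid and Cs2CO3, giving the C2-symmetric diene-diol A4.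
- For it: one catalytic step from a commodity diol sets two stereocentres, needs no dialdehyde, and the enantiomeric purity is amplified because the minor pathway ends in the meso isomer. For C9 and C13 this is more step-economical than the two stoichiometric allylborations used in the chosen route.
- Against it: the two allyl termini of A4 are homotopic, but the C9 side of the target needs the C7 carbinol two carbons away while the C13 side needs three methylenes to C17. The termini must therefore be told apart by a statistical mono-functionalisation. The step covers eleven of forty carbons and two of eleven stereocentres, and the syn 1,5 pairs cannot be made this way.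
- Comparison: it leaves open how the large pieces are joined. The chosen strategy concedes the economy at C9/C13 and offers instead a union of two different aldehydes with no desymmetrisation, placed at the point of highest convergence.

**Alternative 3:** The bonds C15–C16 and C18–C19 would be cut around C17. The lithiated dithiane A6 (C5–C15) would open (R)-epichlorohydrin A5 at its CH2 terminus; the alkoxide would close to the C17–C18 epoxide on warming, and the lithiated dithiane A7 (C19–C40) would open that epoxide, giving A8 with dithianes at C15 and C19 and a free O17.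
- For it: it is also a one-flask three-component union, and the C17 configuration is bought with A5 rather than induced, so on stereochemical certainty at its one centre it is stronger than the chosen step.
- Against it: C15 and C19 are plain methylenes in the target, so two thioketals must be made and later removed reductively on a large molecule. The carbanions sit 1,3 to silyl ethers on C13 and C21, a geometry open to 1,4-silyl migration from oxygen to carbon under the polar conditions such openings need. The second opening uses a very large nucleophile, and the step sets one stereocentre.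
- Comparison: the chosen linchpin sets two stereocentres, is erased by one mild saturation instead of two desulfurisations, and its fragments end in aldehydes that arise directly from the iterative chain growth.

Key step: step 33

Remark: TBS = tert-butyldimethylsilyl, PMB = 4-methoxybenzyl, Ipc = isopinocampheyl; atom numbers C1–C40 are those of the open chain; boranes 7 and 17 are assumed to be bought as pentane solutions and (−)-Ipc2BH to be made fresh from (+)-α-pinene and BH3·SMe2; the CIP descriptors at C13, C17, C21, C25 and C27 change in places along the route only because substituent priorities change, never because a centre is inverted.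

## Route

### Fragment C25–C40 (steps 1–16)

Step 1
Reactants: 1 (4S)-4-benzyl-1,3-oxazolidin-2-one; 2 hexanoyl chloride
Product: 3 (4S)-4-benzyl-3-hexanoyl-1,3-oxazolidin-2-one
Conditions: n-BuLi, THF, −78 °C; then 2, −78 → 0 °C
Reagents that add atoms: none
Why: N-acylation of the lithiated oxazolidinone by the acid chloride is the standard entry to an Evans imide; the hexanoyl group supplies C35–C40.

Step 2
Reactants: 3
Product: 4 (4S)-4-benzyl-3-[(2S)-2-methylhexanoyl]-1,3-oxazolidin-2-one
Conditions: NaN(SiMe3)2, THF, −78 °C; MeI, −78 → −40 °C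
Reagents that add atoms: iodomethane, CI
Why: Evans alkylation: the chelated (Z)-sodium enolate is methylated on the face away from the benzyl group, which sets C36 as S; the minor diastereomer should be removable by chromatography.

Step 3
Reactants: 4
Product: 5 (2S)-2-methylhexan-1-ol
Conditions: LiBH4, MeOH (1 equiv), Et2O, 0 °C
Reagents that add atoms: none
Why: Hydride attacks the exocyclic imide carbonyl and releases the primary alcohol without touching the α-stereocentre; the auxiliary is recovered.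

Step 4
Reactants: 5
Product: 6 (2S)-2-methylhexanal
Conditions: Dess–Martin periodinane, CH2Cl2, 0 °C → rt; used at once as a filtered solution
Reagents that add atoms: none
Why: Dess–Martin oxidation is mild enough that the α-branched aldehyde should form without epimerisation; it is volatile and is not stored.

Step 5
Reactants: 6; 7 (+)-B-allyldiisopinocampheylborane (Ipc groups from (−)-α-pinene)
Product: 8 (4R,5S)-5-methylnon-1-en-4-ol
Conditions: Et2O/pentane, −78 °C; then NaOH, H2O2, 0 °C → rt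
Reagents that add atoms: none
Why: Brown allylation through a chair transition state; the Ipc groups of 7 choose the aldehyde face that gives 35R, and this reagent control should override the weak Felkin preference of the α-methyl group, giving the 35,36-anti product; C32–C34 are added.

Step 6
Reactants: 8
Product: 9 (4R,5S)-4-(PMB-oxy)-5-methylnon-1-ene
Conditions: NaH, 4-methoxybenzyl chloride, Bu4NI (cat.), THF/DMF, 0 °C → rt
Reagents that add atoms: 4-methoxybenzyl chloride, COc1ccc(CCl)cc1
Why: Williamson etherification of the sodium alkoxide; PMB is chosen for O35 because it alone can later be removed oxidatively in the presence of silyl ethers.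

Step 7
Reactants: 9
Product: 10 (3R,4S)-3-(PMB-oxy)-4-methyloctanal
Conditions: OsO4 (cat.), NaIO4, 2,6-lutidine, dioxane/H2O, rt
Reagents that add atoms: sodium periodate, [Na+].[O-]I(=O)(=O)=O
Why: Lemieux–Johnson cleavage (catalytic osmylation, then periodate cleavage of the diol) turns the terminal alkene into the C33 aldehyde; the lutidine buffer should prevent β-elimination of the PMB ether.

Step 8
Reactants: 10; 7
Product: 11 (4R,6R,7S)-6-(PMB-oxy)-7-methylundec-1-en-4-ol
Conditions: Et2O/pentane, −78 °C; then NaOH, H2O2, 0 °C → rt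
Reagents that add atoms: none
Why: Second Brown allylation; the reagent sets C33 as R, 1,3-syn to O35, the β-alkoxy group having only a small influence in the closed transition state; C30–C32 are added.

Step 9
Reactants: 11
Product: 12 (4R,6R,7S)-4-(TBS-oxy)-6-(PMB-oxy)-7-methylundec-1-ene
Conditions: TBSCl, imidazole, DMF, rt
Reagents that add atoms: tert-butyldimethylsilyl chloride, CC(C)(C)[Si](C)(C)Cl
Why: Silylation of the secondary alcohol; the ether keeps O33 from closing a lactol onto the aldehyde formed next.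

Step 10
Reactants: 12
Product: 13 (5R,7R,8S)-5-(TBS-oxy)-7-(PMB-oxy)-8-methyldodecanal
Conditions: Rh(acac)(CO)2 (1 mol %), BIPHEPHOS (3 mol %), CO/H2 (1:1, 5 bar), toluene, 60 °C
Reagents that add atoms: carbon monoxide, [C-]#[O+]
Why: Rhodium-catalysed hydroformylation with a wide-bite-angle bisphosphite places the formyl group on the terminal carbon, adding C29 and leaving the three methylenes C30–C32; ethers are inert and no stereocentre is touched.

Step 11
Reactants: 13; 7
Product: 14 (4S,8R,10R,11S)-8-(TBS-oxy)-10-(PMB-oxy)-11-methylpentadec-1-en-4-ol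
Conditions: Et2O/pentane, −78 °C; then NaOH, H2O2, 0 °C → rt
Reagents that add atoms: none
Why: Brown allylation of an unbranched aldehyde; C29 is five atoms from C33, so its configuration (S here) comes from the reagent alone.

Step 12
Reactants: 14
Product: 15 (4S,8R,10R,11S)-4,8-bis(TBS-oxy)-10-(PMB-oxy)-11-methylpentadec-1-ene
Conditions: TBSCl, imidazole, DMF, rt
Reagents that add atoms: tert-butyldimethylsilyl chloride, CC(C)(C)[Si](C)(C)Cl
Why: Routine silylation of O29 before the alkene is cleaved.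

Step 13
Reactants: 15
Product: 16 (3S,7R,9R,10S)-3,7-bis(TBS-oxy)-9-(PMB-oxy)-10-methyltetradecanal
Conditions: OsO4 (cat.), NaIO4, 2,6-lutidine, dioxane/H2O, rt
Reagents that add atoms: sodium periodate, [Na+].[O-]I(=O)(=O)=O
Why: Lemieux–Johnson cleavage of the terminal alkene gives the C27 aldehyde; silyl and PMB ethers are stable to the buffered conditions.

Step 14
Reactants: 16; 17 (−)-B-allyldiisopinocampheylborane (Ipc groups from (+)-α-pinene)
Product: 18 (4S,6S,10R,12R,13S)-6,10-bis(TBS-oxy)-12-(PMB-oxy)-13-methylheptadec-1-en-4-ol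
Conditions: Et2O/pentane, −78 °C; then NaOH, H2O2, 0 °C → rt
Reagents that add atoms: none
Why: Brown allylation with the other antipode of the reagent sets C27 1,3-anti to O29; reagent control is expected to dominate the small bias of the β-silyloxy group.

Step 15
Reactants: 18
Product: 19 (4S,6S,10R,12R,13S)-4,6,10-tris(TBS-oxy)-12-(PMB-oxy)-13-methylheptadec-1-ene
Conditions: TBSCl, imidazole, DMF, rt
Reagents that add atoms: tert-butyldimethylsilyl chloride, CC(C)(C)[Si](C)(C)Cl
Why: Routine silylation of O27.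

Step 16
Reactants: 19
Product: 20 (3R,5S,9R,11R,12S)-3,5,9-tris(TBS-oxy)-11-(PMB-oxy)-12-methylhexadecanal
Conditions: OsO4 (cat.), NaIO4, 2,6-lutidine, dioxane/H2O, rt
Reagents that add atoms: sodium periodate, [Na+].[O-]I(=O)(=O)=O
Why: Lemieux–Johnson cleavage gives the C25 aldehyde, the first partner of the key step; it should be used soon, since β-silyloxy aldehydes eliminate on standing.

### Fragment C1–C21 (steps 17–31)

Step 17
Reactants: 21 methyl but-2-ynoate
Product: 22 methyl (2Z)-3-iodobut-2-enoate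
Conditions: NaI, AcOH, 110 °C
Reagents that add atoms: sodium iodide, [Na+].[I-]
Why: Conjugate addition of iodide to the ynoate and protonation of the allenolate give net anti addition of HI, so iodine ends cis to the ester (Z).

Step 18
Reactants: 23 4,4-diethoxybut-1-ene; 22
Product: 25 methyl (2Z)-7,7-diethoxy-3-methylhept-2-enoate, via alkyl-9-BBN adduct 24 (not isolated)
Conditions: 9-BBN, THF, 0 °C → rt; then 22, Pd(dppf)Cl2 (5 mol %), Ph3As, Cs2CO3, DMF/H2O, rt
Reagents that add atoms: none
Why: Anti-Markovnikov hydroboration gives the primary alkylborane 24, which couples with the vinyl iodide with retention of geometry (B-alkyl Suzuki–Miyaura coupling), forming C3–C4 and fixing the Z-enoate; acetal and ester tolerate aqueous carbonate at room temperature.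

Step 19
Reactants: 25
Product: 26 methyl (2Z)-3-methyl-7-oxohept-2-enoate
Conditions: 1 M HCl, THF, rt
Reagents that add atoms: water, O
Why: Acid hydrolysis of the diethyl acetal frees the C7 aldehyde; the conjugated ester is stable to dilute acid.

Step 20
Reactants: 26; 7
Product: 27 methyl (2Z,7S)-7-hydroxy-3-methyldeca-2,9-dienoate
Conditions: Et2O/pentane, −78 °C; then NaBO3·4H2O, THF/H2O, rt
Reagents that add atoms: none
Why: Brown allylation of an unbranched aldehyde sets C7 as S by reagent control; allylboranes do not add to the ester, and the perborate work-up avoids hydroxide at the methyl ester.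

Step 21
Reactants: 27
Product: 28 methyl (2Z,7S)-7-(TBS-oxy)-3-methyldeca-2,9-dienoate
Conditions: TBSCl, imidazole, DMF, rt
Reagents that add atoms: tert-butyldimethylsilyl chloride, CC(C)(C)[Si](C)(C)Cl
Why: Routine silylation of O7.

Step 22
Reactants: 28
Product: 29 methyl (2Z,7S)-7-(TBS-oxy)-3-methyl-9-oxonon-2-enoate
Conditions: OsO4 (cat.), NaIO4, 2,6-lutidine, dioxane/H2O, rt
Reagents that add atoms: sodium periodate, [Na+].[O-]I(=O)(=O)=O
Why: Lemieux–Johnson cleavage; electrophilic osmylation should prefer the electron-rich monosubstituted alkene over the electron-poor trisubstituted enoate, giving the C9 aldehyde.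

Step 23
Reactants: 29; 7
Product: 30 methyl (2Z,7S,9R)-7-(TBS-oxy)-9-hydroxy-3-methyldodeca-2,11-dienoate
Conditions: Et2O/pentane, −78 °C; then NaBO3·4H2O, THF/H2O, rt
Reagents that add atoms: none
Why: Brown allylation sets C9 as R, 1,3-syn to O7, under reagent control; from here a wrong enantiomer at an earlier centre shows up as a diastereomer.

Step 24
Reactants: 30
Product: 31 methyl (2Z,7S,9R)-7,9-bis(TBS-oxy)-3-methyldodeca-2,11-dienoate
Conditions: TBSCl, imidazole, DMF, rt
Reagents that add atoms: tert-butyldimethylsilyl chloride, CC(C)(C)[Si](C)(C)Cl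
Why: Routine silylation of O9.

Step 25
Reactants: 31
Product: 32 methyl (2Z,7S,9R)-7,9-bis(TBS-oxy)-3-methyl-13-oxotridec-2-enoate
Conditions: Rh(acac)(CO)2 (1 mol %), BIPHEPHOS (3 mol %), CO/H2 (1:1, 5 bar), toluene, 60 °C
Reagents that add atoms: carbon monoxide, [C-]#[O+]
Why: Linear-selective hydroformylation of the terminal alkene adds C13 as the aldehyde; the trisubstituted conjugated alkene does not react with this catalyst.

Step 26
Reactants: 32; 17
Product: 33 methyl (2Z,7S,9R,13R)-7,9-bis(TBS-oxy)-13-hydroxy-3-methylhexadeca-2,15-dienoate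
Conditions: Et2O/pentane, −78 °C; then NaBO3·4H2O, THF/H2O, rt
Reagents that add atoms: none
Why: Brown allylation with the (+)-α-pinene-derived reagent sets C13 1,5-anti to C9; the centre is remote from all others, so only the reagent decides.

Step 27
Reactants: 33
Product: 34 methyl (2Z,7S,9R,13R)-7,9,13-tris(TBS-oxy)-3-methylhexadeca-2,15-dienoate
Conditions: TBSCl, imidazole, DMF, rt
Reagents that add atoms: tert-butyldimethylsilyl chloride, CC(C)(C)[Si](C)(C)Cl
Why: Routine silylation of O13.

Step 28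
Reactants: 34
Product: 35 methyl (2Z,7S,9R,13R)-7,9,13-tris(TBS-oxy)-3-methyl-17-oxoheptadec-2-enoate
Conditions: Rh(acac)(CO)2 (1 mol %), BIPHEPHOS (3 mol %), CO/H2 (1:1, 5 bar), toluene, 60 °C
Reagents that add atoms: carbon monoxide, [C-]#[O+]
Why: Linear-selective hydroformylation adds C17 as the aldehyde, as in step 25.

Step 29
Reactants: 35; 17
Product: 36 methyl (2Z,7S,9R,13S,17R)-7,9,13-tris(TBS-oxy)-17-hydroxy-3-methylicosa-2,19-dienoate
Conditions: Et2O/pentane, −78 °C; then NaBO3·4H2O, THF/H2O, rt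
Reagents that add atoms: none
Why: Brown allylation with 17 sets C17 1,5-syn to C13 under pure reagent control; the change of the C13 descriptor is a priority effect only.

Step 30
Reactants: 36
Product: 37 methyl (2Z,7S,9R,13S,17R)-7,9,13,17-tetrakis(TBS-oxy)-3-methylicosa-2,19-dienoate
Conditions: TBSCl, imidazole, DMF, rt
Reagents that add atoms: tert-butyldimethylsilyl chloride, CC(C)(C)[Si](C)(C)Cl
Why: Routine silylation of O17.

Step 31
Reactants: 37
Product: 38 methyl (2Z,7S,9R,13S,17R)-7,9,13,17-tetrakis(TBS-oxy)-3-methyl-21-oxohenicos-2-enoate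
Conditions: Rh(acac)(CO)2 (1 mol %), BIPHEPHOS (3 mol %), CO/H2 (1:1, 5 bar), toluene, 60 °C
Reagents that add atoms: carbon monoxide, [C-]#[O+]
Why: The third hydroformylation delivers the C21 aldehyde directly, so the second partner of the key step needs no protecting-group or oxidation step at that terminus.

### Linchpin (step 32)

Step 32
Reactants: 39 3-bromoprop-1-yne
Product: 42 5,5-dimethyl-2-(propa-1,2-dien-1-yl)-1,3,2-dioxaborinane, via allenylmagnesium bromide 40 (not isolated), via allenylboronic acid 41 (not isolated)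
Conditions: Mg, HgCl2 (cat.), Et2O, 0 °C; B(OMe)3, −78 °C; 2 M HCl; then 2,2-dimethylpropane-1,3-diol, MgSO4, rt
Reagents that add atoms: trimethyl borate, COB(OC)OC; 2,2-dimethylpropane-1,3-diol, OCC(C)(C)CO
Why: The Grignard reagent from propargyl bromide exists as the allenyl species and is borylated by trimethyl borate to the allenylboronate; hydrolysis and esterification with the diol give the distillable six-membered boronate.

### Union and completion (steps 33–39)

Step 33
Reactants: 42; 20; 38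
Product: 45 methyl (2Z,7S,9R,13S,17S,21R,23E,25R,27S,29S,33R,35R,36S)-7,9,13,17,27,29,33-heptakis(TBS-oxy)-21,25-dihydroxy-35-(PMB-oxy)-3,36-dimethyltetraconta-2,23-dienoate, via γ-borylallylborane 43 (not isolated), via C24-borylated borinate 44 (not isolated)
Conditions: (−)-Ipc2BH, 42, toluene, 0 °C; 20 (limiting), −78 °C; then 38, −78 °C → rt; NaBO3·4H2O, THF/H2O
Reagents that add atoms: none
Why: (−)-Ipc2BH adds across the terminal C=C of allene 42, and 1,3-boratropic equilibration gives the (E)-γ-borylallylborane 43, which is both an allylborane and, latently, an allylboronate. The dialkylborane end is far more reactive and adds to aldehyde 20 at −78 °C through a chair transition state: the Ipc groups select the aldehyde face (as in Brown crotylation) and fix C25, and the E geometry puts the boronate anti to the new C–O bond, so 44 carries a defined α-boryl stereocentre at C24 (bond C24–C25 formed). When 38 is added and the mixture warms, the α-substituted allylboronate 44 reacts through a second chair in which the C25 side chain on C24 lies equatorial, the arrangement favoured by the small neopentyl glycol ester; this forms C21–C22, gives the E C23=C24 bond and transposes the C24 chirality to C21, hence the 1,5-anti diol. The closest known reaction type is the one-pot double allylboration of two aldehydes with a γ-borylallylborane to give (E)-1,5-anti-pent-2-ene-1,5-diols. No ring is closed. C25 is controlled by the Ipc antipode, C21 by 1,3-chirality transfer from C24. The step needs ordered addition (20 is kept limiting so that no free allylborane meets 38), aldehyde-over-ester chemoselectivity (allylboron reagents do not add to the enoate ester) and E selectivity in the second chair; both aldehydes are unbranched at the α-carbon, the substrate class for which this sequence is established.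

Step 34
Reactants: 45
Product: 46 methyl (2Z,7S,9R,13S,17S,21S,25S,27S,29S,33R,35R,36S)-7,9,13,17,27,29,33-heptakis(TBS-oxy)-21,25-dihydroxy-35-(PMB-oxy)-3,36-dimethyltetracont-2-enoate
Conditions: 2-nitrobenzenesulfonylhydrazide, Et3N, CH2Cl2, rt
Reagents that add atoms: none
Why: Diimide, released from the sulfonylhydrazide, transfers two hydrogens in a concerted syn fashion to the isolated disubstituted C23=C24 bond, which should react faster than the trisubstituted enoate; there is no hydrogenolysis of the PMB ether and no stereocentre is affected.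

Step 35
Reactants: 46
Product: 47 methyl (2Z,7S,9R,13S,17R,21R,25S,27S,29S,33R,35R,36S)-7,9,13,17,21,25,27,29,33-nonakis(TBS-oxy)-35-(PMB-oxy)-3,36-dimethyltetracont-2-enoate
Conditions: TBSOTf, 2,6-lutidine, CH2Cl2, −78 → 0 °C
Reagents that add atoms: tert-butyldimethylsilyl trifluoromethanesulfonate, CC(C)(C)[Si](C)(C)OS(=O)(=O)C(F)(F)F
Why: Silylation of O21 and O25 makes all nine chain hydroxyls alike and leaves O35 as the only oxygen with a different protecting group.

Step 36
Reactants: 47
Product: 48 methyl (2Z,7S,9R,13S,17R,21R,25S,27S,29S,33R,35R,36S)-7,9,13,17,21,25,27,29,33-nonakis(TBS-oxy)-35-hydroxy-3,36-dimethyltetracont-2-enoate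
Conditions: DDQ, CH2Cl2/pH 7 buffer, 0 °C
Reagents that add atoms: none
Why: Oxidative cleavage of the electron-rich PMB ether by DDQ frees O35; silyl ethers and the electron-poor enoate are not oxidised, and the only allylic alcohol of the route was removed in step 34.

Step 37
Reactants: 48
Product: 49 (2Z,7S,9R,13S,17R,21R,25S,27S,29S,33R,35R,36S)-7,9,13,17,21,25,27,29,33-nonakis(TBS-oxy)-35-hydroxy-3,36-dimethyltetracont-2-enoic acid
Conditions: Me3SnOH, ClCH2CH2Cl, 80 °C; 0.01 M KHSO4 wash
Reagents that add atoms: trimethyltin hydroxide, C[Sn](C)(C)O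
Why: Tin-mediated hydroxide transfer cleaves the methyl ester under near-neutral conditions, so the silyl ethers survive and the Z-enoate is not exposed to strong base.

Step 38
Reactants: 49
Product: 51 (3Z,8S,10R,14S,18R,22R,26S,28S,30S,34R,36R)-8,10,14,18,22,26,28,30,34-nonakis(TBS-oxy)-36-[(2S)-hexan-2-yl]-4-methyl-1-oxacyclohexatriacont-3-en-2-one, via mixed anhydride 50 (not isolated)
Conditions: 2-methyl-6-nitrobenzoic anhydride, DMAP, CH2Cl2, rt, slow addition (about 1 mM)
Reagents that add atoms: none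
Why: Shiina macrolactonisation: the carboxylate forms the mixed anhydride 50, whose hindered aroyl carbonyl directs DMAP to the substrate acyl group, and the only free hydroxyl, O35, closes the 36-membered ring under high dilution; the large ring is unstrained and C35 keeps its configuration because the C–O bond is not broken.

Step 39
Reactants: 51
Product: 52 (3Z,8S,10R,14S,18R,22R,26S,28S,30S,34R,36R)-36-[(2S)-hexan-2-yl]-8,10,14,18,22,26,28,30,34-nonahydroxy-4-methyl-1-oxacyclohexatriacont-3-en-2-one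
Conditions: HF·pyridine, pyridine, THF, 0 °C → rt
Reagents that add atoms: none
Why: Buffered fluoride removes all nine secondary silyl ethers; the mildly acidic medium is chosen because basic fluoride could promote acyl migration from O35 to O33 or attack on the enoate.

## Compound list

1 | (4S)-4-benzyl-1,3-oxazolidin-2-one | O=C1N[C@@H](Cc2ccccc2)CO1 | starting material
2 | hexanoyl chloride | CCCCCC(=O)Cl | starting material
3 | (4S)-4-benzyl-3-hexanoyl-1,3-oxazolidin-2-one | CCCCCC(=O)N1[C@@H](Cc2ccccc2)COC1=O | intermediate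
4 | (4S)-4-benzyl-3-[(2S)-2-methylhexanoyl]-1,3-oxazolidin-2-one | CCCC[C@H](C)C(=O)N1[C@@H](Cc2ccccc2)COC1=O | intermediate
5 | (2S)-2-methylhexan-1-ol | CCCC[C@H](C)CO | intermediate
6 | (2S)-2-methylhexanal | CCCC[C@H](C)C=O | intermediate
7 | (+)-B-allyldiisopinocampheylborane, both Ipc groups from (−)-α-pinene | C=CCB([C@H]1C[C@H]2C[C@@H]([C@@H]1C)C2(C)C)[C@H]1C[C@H]2C[C@@H]([C@@H]1C)C2(C)C | starting material
8 | (4R,5S)-5-methylnon-1-en-4-ol | CCCC[C@H](C)[C@H](O)CC=C | intermediate
9 | (4R,5S)-4-(PMB-oxy)-5-methylnon-1-ene | CCCC[C@H](C)[C@H](OCc1ccc(OC)cc1)CC=C | intermediate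
10 | (3R,4S)-3-(PMB-oxy)-4-methyloctanal | CCCC[C@H](C)[C@H](OCc1ccc(OC)cc1)CC=O | intermediate
11 | (4R,6R,7S)-6-(PMB-oxy)-7-methylundec-1-en-4-ol | CCCC[C@H](C)[C@H](OCc1ccc(OC)cc1)C[C@H](O)CC=C | intermediate
12 | (4R,6R,7S)-4-(TBS-oxy)-6-(PMB-oxy)-7-methylundec-1-ene | CCCC[C@H](C)[C@H](OCc1ccc(OC)cc1)C[C@H](O[Si](C)(C)C(C)(C)C)CC=C | intermediate
13 | (5R,7R,8S)-5-(TBS-oxy)-7-(PMB-oxy)-8-methyldodecanal | CCCC[C@H](C)[C@H](OCc1ccc(OC)cc1)C[C@H](O[Si](C)(C)C(C)(C)C)CCCC=O | intermediate
14 | (4S,8R,10R,11S)-8-(TBS-oxy)-10-(PMB-oxy)-11-methylpentadec-1-en-4-ol | CCCC[C@H](C)[C@H](OCc1ccc(OC)cc1)C[C@H](O[Si](C)(C)C(C)(C)C)CCC[C@H](O)CC=C | intermediate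
15 | (4S,8R,10R,11S)-4,8-bis(TBS-oxy)-10-(PMB-oxy)-11-methylpentadec-1-ene | CCCC[C@H](C)[C@H](OCc1ccc(OC)cc1)C[C@H](O[Si](C)(C)C(C)(C)C)CCC[C@H](O[Si](C)(C)C(C)(C)C)CC=C | intermediate
16 | (3S,7R,9R,10S)-3,7-bis(TBS-oxy)-9-(PMB-oxy)-10-methyltetradecanal | CCCC[C@H](C)[C@H](OCc1ccc(OC)cc1)C[C@H](O[Si](C)(C)C(C)(C)C)CCC[C@H](O[Si](C)(C)C(C)(C)C)CC=O | intermediate
17 | (−)-B-allyldiisopinocampheylborane, both Ipc groups from (+)-α-pinene | C=CCB([C@@H]1C[C@@H]2C[C@H]([C@H]1C)C2(C)C)[C@@H]1C[C@@H]2C[C@H]([C@H]1C)C2(C)C | starting material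
18 | (4S,6S,10R,12R,13S)-6,10-bis(TBS-oxy)-12-(PMB-oxy)-13-methylheptadec-1-en-4-ol | CCCC[C@H](C)[C@H](OCc1ccc(OC)cc1)C[C@H](O[Si](C)(C)C(C)(C)C)CCC[C@H](O[Si](C)(C)C(C)(C)C)C[C@@H](O)CC=C | intermediate
19 | (4S,6S,10R,12R,13S)-4,6,10-tris(TBS-oxy)-12-(PMB-oxy)-13-methylheptadec-1-ene | CCCC[C@H](C)[C@H](OCc1ccc(OC)cc1)C[C@H](O[Si](C)(C)C(C)(C)C)CCC[C@H](O[Si](C)(C)C(C)(C)C)C[C@@H](O[Si](C)(C)C(C)(C)C)CC=C | intermediate
20 | (3R,5S,9R,11R,12S)-3,5,9-tris(TBS-oxy)-11-(PMB-oxy)-12-methylhexadecanal (C25–C40 aldehyde) | CCCC[C@H](C)[C@H](OCc1ccc(OC)cc1)C[C@H](O[Si](C)(C)C(C)(C)C)CCC[C@H](O[Si](C)(C)C(C)(C)C)C[C@@H](O[Si](C)(C)C(C)(C)C)CC=O | intermediate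
21 | methyl but-2-ynoate | CC#CC(=O)OC | starting material
22 | methyl (2Z)-3-iodobut-2-enoate | C/C(I)=C/C(=O)OC | intermediate
23 | 4,4-diethoxybut-1-ene | C=CCC(OCC)OCC | starting material
24 | 9-(4,4-diethoxybutyl)-9-borabicyclo[3.3.1]nonane | CCOC(CCCB1C2CCCC1CCC2)OCC | intermediate
25 | methyl (2Z)-7,7-diethoxy-3-methylhept-2-enoate | CCOC(CCC/C(C)=C\C(=O)OC)OCC | intermediate
26 | methyl (2Z)-3-methyl-7-oxohept-2-enoate | O=CCCC/C(C)=C\C(=O)OC | intermediate
27 | methyl (2Z,7S)-7-hydroxy-3-methyldeca-2,9-dienoate | C=CC[C@@H](O)CCC/C(C)=C\C(=O)OC | intermediate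
28 | methyl (2Z,7S)-7-(TBS-oxy)-3-methyldeca-2,9-dienoate | C=CC[C@@H](O[Si](C)(C)C(C)(C)C)CCC/C(C)=C\C(=O)OC | intermediate
29 | methyl (2Z,7S)-7-(TBS-oxy)-3-methyl-9-oxonon-2-enoate | O=CC[C@@H](O[Si](C)(C)C(C)(C)C)CCC/C(C)=C\C(=O)OC | intermediate
30 | methyl (2Z,7S,9R)-7-(TBS-oxy)-9-hydroxy-3-methyldodeca-2,11-dienoate | C=CC[C@@H](O)C[C@@H](O[Si](C)(C)C(C)(C)C)CCC/C(C)=C\C(=O)OC | intermediate
31 | methyl (2Z,7S,9R)-7,9-bis(TBS-oxy)-3-methyldodeca-2,11-dienoate | C=CC[C@@H](O[Si](C)(C)C(C)(C)C)C[C@@H](O[Si](C)(C)C(C)(C)C)CCC/C(C)=C\C(=O)OC | intermediate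
32 | methyl (2Z,7S,9R)-7,9-bis(TBS-oxy)-3-methyl-13-oxotridec-2-enoate | O=CCCC[C@@H](O[Si](C)(C)C(C)(C)C)C[C@@H](O[Si](C)(C)C(C)(C)C)CCC/C(C)=C\C(=O)OC | intermediate
33 | methyl (2Z,7S,9R,13R)-7,9-bis(TBS-oxy)-13-hydroxy-3-methylhexadeca-2,15-dienoate | C=CC[C@H](O)CCC[C@@H](O[Si](C)(C)C(C)(C)C)C[C@@H](O[Si](C)(C)C(C)(C)C)CCC/C(C)=C\C(=O)OC | intermediate
34 | methyl (2Z,7S,9R,13R)-7,9,13-tris(TBS-oxy)-3-methylhexadeca-2,15-dienoate | C=CC[C@H](O[Si](C)(C)C(C)(C)C)CCC[C@@H](O[Si](C)(C)C(C)(C)C)C[C@@H](O[Si](C)(C)C(C)(C)C)CCC/C(C)=C\C(=O)OC | intermediate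
35 | methyl (2Z,7S,9R,13R)-7,9,13-tris(TBS-oxy)-3-methyl-17-oxoheptadec-2-enoate | O=CCCC[C@H](O[Si](C)(C)C(C)(C)C)CCC[C@@H](O[Si](C)(C)C(C)(C)C)C[C@@H](O[Si](C)(C)C(C)(C)C)CCC/C(C)=C\C(=O)OC | intermediate
36 | methyl (2Z,7S,9R,13S,17R)-7,9,13-tris(TBS-oxy)-17-hydroxy-3-methylicosa-2,19-dienoate | C=CC[C@H](O)CCC[C@H](O[Si](C)(C)C(C)(C)C)CCC[C@@H](O[Si](C)(C)C(C)(C)C)C[C@@H](O[Si](C)(C)C(C)(C)C)CCC/C(C)=C\C(=O)OC | intermediate
37 | methyl (2Z,7S,9R,13S,17R)-7,9,13,17-tetrakis(TBS-oxy)-3-methylicosa-2,19-dienoate | C=CC[C@H](O[Si](C)(C)C(C)(C)C)CCC[C@H](O[Si](C)(C)C(C)(C)C)CCC[C@@H](O[Si](C)(C)C(C)(C)C)C[C@@H](O[Si](C)(C)C(C)(C)C)CCC/C(C)=C\C(=O)OC | intermediate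
38 | methyl (2Z,7S,9R,13S,17R)-7,9,13,17-tetrakis(TBS-oxy)-3-methyl-21-oxohenicos-2-enoate (C1–C21 aldehyde) | O=CCCC[C@H](O[Si](C)(C)C(C)(C)C)CCC[C@H](O[Si](C)(C)C(C)(C)C)CCC[C@@H](O[Si](C)(C)C(C)(C)C)C[C@@H](O[Si](C)(C)C(C)(C)C)CCC/C(C)=C\C(=O)OC | intermediate
39 | 3-bromoprop-1-yne (propargyl bromide) | C#CCBr | starting material
40 | propa-1,2-dien-1-ylmagnesium bromide | C=C=C[Mg]Br | intermediate
41 | propa-1,2-dien-1-ylboronic acid | C=C=CB(O)O | intermediate
42 | 5,5-dimethyl-2-(propa-1,2-dien-1-yl)-1,3,2-dioxaborinane | C=C=CB1OCC(C)(C)CO1 | intermediate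
43 | (E)-[3-(5,5-dimethyl-1,3,2-dioxaborinan-2-yl)prop-2-en-1-yl]bis(isopinocampheyl)borane, Ipc from (+)-α-pinene | CC1(C)COB(/C=C/CB([C@@H]2C[C@@H]3C[C@H]([C@H]2C)C3(C)C)[C@@H]2C[C@@H]3C[C@H]([C@H]2C)C3(C)C)OC1 | intermediate
44 | C22–C40 allylboronate: O25 bis(isopinocampheyl)borinate, neopentyl glycol boronate on C24 (24,25-anti), C22=C23 vinyl group | CCCC[C@H](C)[C@H](OCc1ccc(OC)cc1)C[C@H](O[Si](C)(C)C(C)(C)C)CCC[C@H](O[Si](C)(C)C(C)(C)C)C[C@@H](O[Si](C)(C)C(C)(C)C)C[C@@H](OB([C@@H]1C[C@@H]2C[C@H]([C@H]1C)C2(C)C)[C@@H]1C[C@@H]2C[C@H]([C@H]1C)C2(C)C)[C@@H](B1OCC(C)(C)CO1)C=C | intermediate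
45 | methyl (2Z,7S,9R,13S,17S,21R,23E,25R,27S,29S,33R,35R,36S)-7,9,13,17,27,29,33-heptakis(TBS-oxy)-21,25-dihydroxy-35-(PMB-oxy)-3,36-dimethyltetraconta-2,23-dienoate | CCCC[C@H](C)[C@H](OCc1ccc(OC)cc1)C[C@H](O[Si](C)(C)C(C)(C)C)CCC[C@H](O[Si](C)(C)C(C)(C)C)C[C@@H](O[Si](C)(C)C(C)(C)C)C[C@@H](O)/C=C/C[C@H](O)CCC[C@H](O[Si](C)(C)C(C)(C)C)CCC[C@H](O[Si](C)(C)C(C)(C)C)CCC[C@@H](O[Si](C)(C)C(C)(C)C)C[C@@H](O[Si](C)(C)C(C)(C)C)CCC/C(C)=C\C(=O)OC | intermediate
46 | methyl (2Z,7S,9R,13S,17S,21S,25S,27S,29S,33R,35R,36S)-7,9,13,17,27,29,33-heptakis(TBS-oxy)-21,25-dihydroxy-35-(PMB-oxy)-3,36-dimethyltetracont-2-enoate | CCCC[C@H](C)[C@H](OCc1ccc(OC)cc1)C[C@H](O[Si](C)(C)C(C)(C)C)CCC[C@H](O[Si](C)(C)C(C)(C)C)C[C@@H](O[Si](C)(C)C(C)(C)C)C[C@@H](O)CCC[C@H](O)CCC[C@H](O[Si](C)(C)C(C)(C)C)CCC[C@H](O[Si](C)(C)C(C)(C)C)CCC[C@@H](O[Si](C)(C)C(C)(C)C)C[C@@H](O[Si](C)(C)C(C)(C)C)CCC/C(C)=C\C(=O)OC | intermediate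
47 | methyl (2Z,7S,9R,13S,17R,21R,25S,27S,29S,33R,35R,36S)-7,9,13,17,21,25,27,29,33-nonakis(TBS-oxy)-35-(PMB-oxy)-3,36-dimethyltetracont-2-enoate | CCCC[C@H](C)[C@H](OCc1ccc(OC)cc1)C[C@H](O[Si](C)(C)C(C)(C)C)CCC[C@H](O[Si](C)(C)C(C)(C)C)C[C@@H](O[Si](C)(C)C(C)(C)C)C[C@@H](O[Si](C)(C)C(C)(C)C)CCC[C@H](O[Si](C)(C)C(C)(C)C)CCC[C@H](O[Si](C)(C)C(C)(C)C)CCC[C@H](O[Si](C)(C)C(C)(C)C)CCC[C@@H](O[Si](C)(C)C(C)(C)C)C[C@@H](O[Si](C)(C)C(C)(C)C)CCC/C(C)=C\C(=O)OC | intermediate
48 | methyl (2Z,7S,9R,13S,17R,21R,25S,27S,29S,33R,35R,36S)-7,9,13,17,21,25,27,29,33-nonakis(TBS-oxy)-35-hydroxy-3,36-dimethyltetracont-2-enoate | CCCC[C@H](C)[C@H](O)C[C@H](O[Si](C)(C)C(C)(C)C)CCC[C@H](O[Si](C)(C)C(C)(C)C)C[C@@H](O[Si](C)(C)C(C)(C)C)C[C@@H](O[Si](C)(C)C(C)(C)C)CCC[C@H](O[Si](C)(C)C(C)(C)C)CCC[C@H](O[Si](C)(C)C(C)(C)C)CCC[C@H](O[Si](C)(C)C(C)(C)C)CCC[C@@H](O[Si](C)(C)C(C)(C)C)C[C@@H](O[Si](C)(C)C(C)(C)C)CCC/C(C)=C\C(=O)OC | intermediate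
49 | (2Z,7S,9R,13S,17R,21R,25S,27S,29S,33R,35R,36S)-7,9,13,17,21,25,27,29,33-nonakis(TBS-oxy)-35-hydroxy-3,36-dimethyltetracont-2-enoic acid | CCCC[C@H](C)[C@H](O)C[C@H](O[Si](C)(C)C(C)(C)C)CCC[C@H](O[Si](C)(C)C(C)(C)C)C[C@@H](O[Si](C)(C)C(C)(C)C)C[C@@H](O[Si](C)(C)C(C)(C)C)CCC[C@H](O[Si](C)(C)C(C)(C)C)CCC[C@H](O[Si](C)(C)C(C)(C)C)CCC[C@H](O[Si](C)(C)C(C)(C)C)CCC[C@@H](O[Si](C)(C)C(C)(C)C)C[C@@H](O[Si](C)(C)C(C)(C)C)CCC/C(C)=C\C(=O)O | intermediate
50 | mixed anhydride of 49 with 2-methyl-6-nitrobenzoic acid | CCCC[C@H](C)[C@H](O)C[C@H](O[Si](C)(C)C(C)(C)C)CCC[C@H](O[Si](C)(C)C(C)(C)C)C[C@@H](O[Si](C)(C)C(C)(C)C)C[C@@H](O[Si](C)(C)C(C)(C)C)CCC[C@H](O[Si](C)(C)C(C)(C)C)CCC[C@H](O[Si](C)(C)C(C)(C)C)CCC[C@H](O[Si](C)(C)C(C)(C)C)CCC[C@@H](O[Si](C)(C)C(C)(C)C)C[C@@H](O[Si](C)(C)C(C)(C)C)CCC/C(C)=C\C(=O)OC(=O)c1c(C)cccc1[N+](=O)[O-] | intermediate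
51 | (3Z,8S,10R,14S,18R,22R,26S,28S,30S,34R,36R)-8,10,14,18,22,26,28,30,34-nonakis(TBS-oxy)-36-[(2S)-hexan-2-yl]-4-methyl-1-oxacyclohexatriacont-3-en-2-one | CCCC[C@H](C)[C@H]1C[C@H](O[Si](C)(C)C(C)(C)C)CCC[C@H](O[Si](C)(C)C(C)(C)C)C[C@@H](O[Si](C)(C)C(C)(C)C)C[C@@H](O[Si](C)(C)C(C)(C)C)CCC[C@H](O[Si](C)(C)C(C)(C)C)CCC[C@H](O[Si](C)(C)C(C)(C)C)CCC[C@H](O[Si](C)(C)C(C)(C)C)CCC[C@@H](O[Si](C)(C)C(C)(C)C)C[C@@H](O[Si](C)(C)C(C)(C)C)CCC/C(C)=C\C(=O)O1 | intermediate
52 | (3Z,8S,10R,14S,18R,22R,26S,28S,30S,34R,36R)-36-[(2S)-hexan-2-yl]-8,10,14,18,22,26,28,30,34-nonahydroxy-4-methyl-1-oxacyclohexatriacont-3-en-2-one (CNP0126363.4) | CCCC[C@H](C)[C@H]1C[C@H](O)CCC[C@H](O)C[C@@H](O)C[C@@H](O)CCC[C@H](O)CCC[C@H](O)CCC[C@H](O)CCC[C@@H](O)C[C@@H](O)CCC/C(C)=C\C(=O)O1 | target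

## Step count and least certain steps

Total step count: 39. Longest linear sequence: 23 steps (steps 1–16, then 33–39); the C1–C21 branch runs 15 steps (17–31) before the union.

**Step 33 (key step).** The most likely failures are loss of the required order of events (free allylborane meeting 38, or unreacted 20 meeting 44, giving homo-coupled diols), erosion of E selectivity and of the chirality transfer to C21 if the axial transition state competes for such large partners, and a sluggish second allylboration of the big aldehyde at ambient temperature. The fallback is a stepwise union by cross-metathesis and reagent-controlled reduction; it sets out from 20 and 38 and comes back at 46. Aldehyde 20 would be allylated with 17 (conditions of step 14) to the C25 homoallylic alcohol (4S,6S,8S,12R,14R,15S)-6,8,12-tris(TBS-oxy)-14-(PMB-oxy)-15-methylnonadec-1-en-4-ol F1. Aldehyde 38 would be treated with CH2=CHMgBr (THF, −78 °C) to give the allylic alcohol methyl (2Z,7S,9R,13S,17S)-7,9,13,17-tetrakis(TBS-oxy)-21-hydroxy-3-methyltricosa-2,22-dienoate F2 as a mixture of C21 epimers, and Dess–Martin oxidation would give the vinyl ketone methyl (2Z,7S,9R,13S,17R)-7,9,13,17-tetrakis(TBS-oxy)-3-methyl-21-oxotricosa-2,22-dienoate F3. Cross-metathesis of F1 with F3 (second-generation Hoveyda–Grubbs catalyst, CH2Cl2, 40 °C) should join C22 to C23 with loss of ethene and give the (E)-enone methyl (2Z,7S,9R,13S,17R,22E,25S,27S,29S,33R,35R,36S)-7,9,13,17,27,29,33-heptakis(TBS-oxy)-25-hydroxy-35-(PMB-oxy)-3,36-dimethyl-21-oxotetraconta-2,22-dienoate F4. Corey–Bakshi–Shibata reduction with the (S)-methyl oxazaborolidine and catecholborane (toluene, −78 °C), the alkenyl arm acting as the large group, should give the 21R ene-diol methyl (2Z,7S,9R,13S,17S,21R,22E,25S,27S,29S,33R,35R,36S)-7,9,13,17,27,29,33-heptakis(TBS-oxy)-21,25-dihydroxy-35-(PMB-oxy)-3,36-dimethyltetraconta-2,22-dienoate F5. F5 is the 22-ene regioisomer of 45, and the diimide conditions of step 34 would take it to 46.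

**Step 38.** The most likely failures are slow acyl transfer to the hindered O35 at high dilution, leading to oligomers, and amine-induced loss of the Z geometry or deconjugation of the activated 3-methyl-2-enoyl unit through a vinylketene. The fallback replaces in-flask anhydride activation by an isolated thioester cyclised under neutral, thiophilic activation (Corey–Nicolaou/Gerlach lactonisation); it sets out from 49 and comes back at 51. Acid 49 with 2,2'-dipyridyl disulfide and PPh3 (toluene, rt) would give the S-(pyridin-2-yl) thioester of 49, S-pyridin-2-yl (2Z,7S,9R,13S,17R,21R,25S,27S,29S,33R,35R,36S)-7,9,13,17,21,25,27,29,33-nonakis(TBS-oxy)-35-hydroxy-3,36-dimethyltetracont-2-enethioate F6. Slow addition of F6 to AgOTf in toluene at high dilution should close the ring to 51 without any amine base.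

**Step 34.** The most likely failure is loss of chemoselectivity: the trans-disubstituted alkene needs a large excess of diimide, and partial saturation of the C2=C3 enoate or stalled conversion may result. The fallback changes the source of selectivity from relative diimide rates to substrate direction: hydroxyl-directed hydrogenation of 45 with [Rh(nbd)(dppb)]BF4 under H2 in CH2Cl2. The allylic O25 and homoallylic O21 hydroxyls bind the cationic metal and deliver hydrogen to C23=C24, while the remote trisubstituted enoate has no such handle. It sets out from 45 and comes back at 46 and makes no new compound (F0).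

**Step 10 (and likewise steps 25, 28 and 31).** The most likely failures are incomplete linear selectivity, double-bond migration before carbonylation, and the practical demands of a pressure reaction on precious material. The fallback builds the same aldehyde by cross-metathesis and conjugate reduction; it sets out from 12 and comes back at 13. Alkene 12 and crotonaldehyde with the second-generation Hoveyda–Grubbs catalyst (CH2Cl2, 40 °C) should give, with loss of propene, the enal (2E,5R,7R,8S)-5-(TBS-oxy)-7-(PMB-oxy)-8-methyldodec-2-enal F7. Conjugate reduction of F7 with [(Ph3P)CuH]6 (benzene, rt) would give 13. The same two operations apply to 31, 34 and 37, where the hindered trisubstituted enoate is expected to react much more slowly with the copper hydride than the disubstituted enal.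

## Further compounds

F1 | step 33 | (4S,6S,8S,12R,14R,15S)-6,8,12-tris(TBS-oxy)-14-(PMB-oxy)-15-methylnonadec-1-en-4-ol | CCCC[C@H](C)[C@H](OCc1ccc(OC)cc1)C[C@H](O[Si](C)(C)C(C)(C)C)CCC[C@H](O[Si](C)(C)C(C)(C)C)C[C@@H](O[Si](C)(C)C(C)(C)C)C[C@@H](O)CC=C
F2 | step 33 | methyl (2Z,7S,9R,13S,17S)-7,9,13,17-tetrakis(TBS-oxy)-21-hydroxy-3-methyltricosa-2,22-dienoate (C21 epimers) | C=CC(O)CCC[C@H](O[Si](C)(C)C(C)(C)C)CCC[C@H](O[Si](C)(C)C(C)(C)C)CCC[C@@H](O[Si](C)(C)C(C)(C)C)C[C@@H](O[Si](C)(C)C(C)(C)C)CCC/C(C)=C\C(=O)OC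
F3 | step 33 | methyl (2Z,7S,9R,13S,17R)-7,9,13,17-tetrakis(TBS-oxy)-3-methyl-21-oxotricosa-2,22-dienoate | C=CC(=O)CCC[C@H](O[Si](C)(C)C(C)(C)C)CCC[C@H](O[Si](C)(C)C(C)(C)C)CCC[C@@H](O[Si](C)(C)C(C)(C)C)C[C@@H](O[Si](C)(C)C(C)(C)C)CCC/C(C)=C\C(=O)OC
F4 | step 33 | methyl (2Z,7S,9R,13S,17R,22E,25S,27S,29S,33R,35R,36S)-7,9,13,17,27,29,33-heptakis(TBS-oxy)-25-hydroxy-35-(PMB-oxy)-3,36-dimethyl-21-oxotetraconta-2,22-dienoate | CCCC[C@H](C)[C@H](OCc1ccc(OC)cc1)C[C@H](O[Si](C)(C)C(C)(C)C)CCC[C@H](O[Si](C)(C)C(C)(C)C)C[C@@H](O[Si](C)(C)C(C)(C)C)C[C@@H](O)C/C=C/C(=O)CCC[C@H](O[Si](C)(C)C(C)(C)C)CCC[C@H](O[Si](C)(C)C(C)(C)C)CCC[C@@H](O[Si](C)(C)C(C)(C)C)C[C@@H](O[Si](C)(C)C(C)(C)C)CCC/C(C)=C\C(=O)OC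
F5 | step 33 | methyl (2Z,7S,9R,13S,17S,21R,22E,25S,27S,29S,33R,35R,36S)-7,9,13,17,27,29,33-heptakis(TBS-oxy)-21,25-dihydroxy-35-(PMB-oxy)-3,36-dimethyltetraconta-2,22-dienoate | CCCC[C@H](C)[C@H](OCc1ccc(OC)cc1)C[C@H](O[Si](C)(C)C(C)(C)C)CCC[C@H](O[Si](C)(C)C(C)(C)C)C[C@@H](O[Si](C)(C)C(C)(C)C)C[C@@H](O)C/C=C/[C@H](O)CCC[C@H](O[Si](C)(C)C(C)(C)C)CCC[C@H](O[Si](C)(C)C(C)(C)C)CCC[C@@H](O[Si](C)(C)C(C)(C)C)C[C@@H](O[Si](C)(C)C(C)(C)C)CCC/C(C)=C\C(=O)OC
F0 | step 34 | none | none
F6 | step 38 | S-pyridin-2-yl (2Z,7S,9R,13S,17R,21R,25S,27S,29S,33R,35R,36S)-7,9,13,17,21,25,27,29,33-nonakis(TBS-oxy)-35-hydroxy-3,36-dimethyltetracont-2-enethioate | CCCC[C@H](C)[C@H](O)C[C@H](O[Si](C)(C)C(C)(C)C)CCC[C@H](O[Si](C)(C)C(C)(C)C)C[C@@H](O[Si](C)(C)C(C)(C)C)C[C@@H](O[Si](C)(C)C(C)(C)C)CCC[C@H](O[Si](C)(C)C(C)(C)C)CCC[C@H](O[Si](C)(C)C(C)(C)C)CCC[C@H](O[Si](C)(C)C(C)(C)C)CCC[C@@H](O[Si](C)(C)C(C)(C)C)C[C@@H](O[Si](C)(C)C(C)(C)C)CCC/C(C)=C\C(=O)Sc1ccccn1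
F7 | step 10 | (2E,5R,7R,8S)-5-(TBS-oxy)-7-(PMB-oxy)-8-methyldodec-2-enal | CCCC[C@H](C)[C@H](OCc1ccc(OC)cc1)C[C@H](O[Si](C)(C)C(C)(C)C)C/C=C/C=O
A1 | alternative 1 | open-chain C4–C40 nonakis-TBS ether with terminal C4=C5 alkene and O35 (Z)-3-iodobut-2-enoate | CCCC[C@H](C)[C@H](OC(=O)/C=C(/C)I)C[C@H](O[Si](C)(C)C(C)(C)C)CCC[C@H](O[Si](C)(C)C(C)(C)C)C[C@@H](O[Si](C)(C)C(C)(C)C)C[C@@H](O[Si](C)(C)C(C)(C)C)CCC[C@H](O[Si](C)(C)C(C)(C)C)CCC[C@H](O[Si](C)(C)C(C)(C)C)CCC[C@H](O[Si](C)(C)C(C)(C)C)CCC[C@@H](O[Si](C)(C)C(C)(C)C)C[C@@H](O[Si](C)(C)C(C)(C)C)CC=C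
A2 | alternative 1 | nonakis-TBS macrolactone (same structure as 51) | CCCC[C@H](C)[C@H]1C[C@H](O[Si](C)(C)C(C)(C)C)CCC[C@H](O[Si](C)(C)C(C)(C)C)C[C@@H](O[Si](C)(C)C(C)(C)C)C[C@@H](O[Si](C)(C)C(C)(C)C)CCC[C@H](O[Si](C)(C)C(C)(C)C)CCC[C@H](O[Si](C)(C)C(C)(C)C)CCC[C@H](O[Si](C)(C)C(C)(C)C)CCC[C@@H](O[Si](C)(C)C(C)(C)C)C[C@@H](O[Si](C)(C)C(C)(C)C)CCC/C(C)=C\C(=O)O1
A3 | alternative 2 | pentane-1,5-diol | OCCCCCO
A4 | alternative 2 | (4R,8R)-undeca-1,10-diene-4,8-diol | C=CC[C@H](O)CCC[C@@H](O)CC=C
A5 | alternative 3 | (R)-epichlorohydrin | ClC[C@H]1CO1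
A6 | alternative 3 | C5–C15 dithiane: 2-substituted 1,3-dithiane with TBS ethers on C7, C9 and C13 and a C5 dioxolane | S1CCCSC1C[C@H](O[Si](C)(C)C(C)(C)C)CCC[C@@H](O[Si](C)(C)C(C)(C)C)C[C@@H](O[Si](C)(C)C(C)(C)C)CC1OCCO1
A7 | alternative 3 | C19–C40 dithiane: 2-substituted 1,3-dithiane with TBS ethers on C21, C25, C27, C29 and C33 and a triethylsilyl ether on C35 | CCCC[C@H](C)[C@H](O[Si](CC)(CC)CC)C[C@H](O[Si](C)(C)C(C)(C)C)CCC[C@H](O[Si](C)(C)C(C)(C)C)C[C@@H](O[Si](C)(C)C(C)(C)C)C[C@@H](O[Si](C)(C)C(C)(C)C)CCC[C@H](O[Si](C)(C)C(C)(C)C)CC1SCCCS1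
A8 | alternative 3 | C5–C40 chain with C15 and C19 dithianes and free C17 hydroxyl | CCCC[C@H](C)[C@H](O[Si](CC)(CC)CC)C[C@H](O[Si](C)(C)C(C)(C)C)CCC[C@H](O[Si](C)(C)C(C)(C)C)C[C@@H](O[Si](C)(C)C(C)(C)C)C[C@@H](O[Si](C)(C)C(C)(C)C)CCC[C@H](O[Si](C)(C)C(C)(C)C)CC1(SCCCS1)C[C@H](O)CC1(SCCCS1)C[C@H](O[Si](C)(C)C(C)(C)C)CCC[C@@H](O[Si](C)(C)C(C)(C)C)C[C@@H](O[Si](C)(C)C(C)(C)C)CC1OCCO1
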